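Wednesday's run, charged with 1.50 times Monday's reagent, had made more left-handed product than Monday's by the same clock, 10.6 % against 7.5 % at 40.0 s and 13.9 % against 11.4 % at 60.0 s, but the gain was smaller than the charge ratio in both pairs.

in all of them: left-handed substrate 0.20 M; right-handed substrate 0.20 M
- Monday's: reagent 0.60 M; free catalyst 1 mM; the very flask that is asked about, followed so far
- Wednesday's: reagent 0.90 M; free catalyst 1 mM; run made earlier
- flask: reagent 0.600 M; free catalyst 1.0 mM

| run | time / s | left-handed product / % | left-handed substrate / % |
|---|---|---|---|
| Monday's | 12.0 | 3.9 | 46.2 |
| Monday's | 25.0 | 6.2 | 44.5 |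
| Monday's | 40.0 | 7.5 | 43.0 |
| Monday's | 50.0 | 9.0 | 39.8 |
| Monday's | 60.0 | 11.4 | 39.4 |
| Wednesday's | 20.0 | 6.7 | 42.7 |
| Wednesday's | 40.0 | 10.6 | 39.5 |
| Wednesday's | 60.0 | 13.9 | 35.0 |
| Wednesday's | 80.0 | 16.6 | 34.6 |
| Wednesday's | 120 | 22.8 | 26.9 |

(readings scatter by 0.5 percentage points)

- free catalyst is single-handed; left-handed substrate and right-handed substrate are mirror images of each other, charged as a racemate, each of them at the stated concentration

* apparent order in reagent when 30 % of the left-handed substrate and right-handed substrate together are converted (percent change of the rate of making left-handed product for one percent more reagent charged)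

I solved two extreme versions of the flask. In the first, the rate ignored the reagent standing in the flask, so the order in charged reagent was zero. In the second, the rate followed that reagent in proportion. The order is asked at a fixed conversion, and that brought in a small correction. Taking one reagent per substrate turned, I had 0.120 M of reagent used by then, at either reagent charge. One percent more charge therefore meant more than one percent more reagent left. I called this the leverage, the charge over the reagent left at that conversion:

leverage = 0.600 M / (0.600 M − 0.120 M) = 1.25

So the second extreme gave 1.25. The two pairs of readings, summed, gave an order of 0.640, with little reagent yet used. Multiplied by the leverage, that made 0.800. I took this as my low estimate, since Wednesday's run was further along on the same clock, so I expected the answer between 0.800 and 1.25.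

The forecast, which differed from my reckoning, gave 0.1: “the catalyst appears saturated and turnover-limited”.

The flask gave 1.1, inside my range, on these equations:

    free catalyst + left-handed substrate ⇌ catalyst intermediate A (K = 1.80 M⁻¹, k = 350 M⁻¹ s⁻¹)
    free catalyst + right-handed substrate ⇌ catalyst intermediate B (K = 2.40 M⁻¹, k = 4300 M⁻¹ s⁻¹)
    reagent + catalyst intermediate A → free catalyst + left-handed product (k = 50.0 M⁻¹ s⁻¹)
    reagent + catalyst intermediate B → free catalyst + right-handed product (k = 25.0 M⁻¹ s⁻¹)
    2 free catalyst ⇌ resting dimer (K = 76000 M⁻¹, k = 1600 M⁻¹ s⁻¹)

At 2.50 min the resting dimer, the resting state here, held 88.4 % of the catalyst, against 1.49 % in catalyst intermediate A and 2.50 % in catalyst intermediate B. Divided by the leverage, the result is an order of 0.912 in the reagent standing in the flask. For Wednesday's charge, the leverage at the same conversion is smaller, at 1.15.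

Readings and results were generated by integration on assumed constants, noise included.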